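The rate constants are assumed; the rest is arithmetic.

There were 3 questions about this flask, and I met them with one factor.

substrate 0.20 M; gas phase 9.7 mM (held); time 30 h

- how much target there is at 30 h, in percent of the substrate charged
- the change that raises the amount of target at 30 h, in percent of the substrate charged most ("none" if none brings more than 2 percentage points) (summer / midnight / none)
- amount of target at 30 h, in percent of the substrate charged, after midnight

- percent here means substrate units held: one homo dimer counts as two
- where a step has two of a species, its rate is k times that concentration squared, and two are used at each turn
- at the start none of the gas is dissolved
- run time (flask): 30 h

    substrate → side product (k1 = 0.00275 s⁻¹)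
    2 substrate → homo dimer (k2 = 0.00131 M⁻¹ s⁻¹)
    substrate + dissolved gas → target (k3 = 0.493 M⁻¹ s⁻¹)
    dissolved gas + target → over-reaction product (k4 = 7.90 × 10⁻⁴ M⁻¹ s⁻¹)
    gas phase ⇌ dissolved gas, rate k5*(csat - [dissolved gas]) (k5 = 0.0111 s⁻¹, csat = 9.7 mM)

I first compared rates at the opening moment. In this flask, substrate went to side product at 0.550 mM s⁻¹, while transfer could bring gas at no more than 0.108 mM s⁻¹, a slower rate. Two extreme flasks, each solved in the head, bracketed the share of substrate turned into target:

gas-starved, transfer ceiling over the side-product loss: 19.6%

saturated from the start, [dissolved gas] = csat: 63.5%

I placed the flask's opening near the starved end, because the uptake coefficient k3[substrate] stood above the transfer coefficient k5, which holds [dissolved gas] below csat while uptake nearly matches supply. That comparison drifted as [substrate] fell, reaching parity at 11.3% of the charge. Weighting the two shares by this fraction, I took 24.5% as formed, setting homo dimer aside as the slower loss.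

Substrate had a half-life of 0.0700 h by the side-product step, far shorter than the run. Afterwards, the uptake coefficient k4[target], even for a full charge of target, stood far below k5. So [dissolved gas] stayed near csat and target decayed by a pseudo-first-order law. This gave the survival factor, the fraction of early-formed target still standing at the end:

survival = exp(−over-reaction constant × csat × time) = 0.437

My estimate was therefore 10.7%. Midnight leaves the factor untouched and raises capture, so I chose it. Summer squares the factor and at most doubles capture, leaving at most 0.874 of the target, a loss.

The forecast gave 11.2% (10% to 12.5%), above my figure, then midnight with 15.4% (13.8% to 17%), holding that “near-saturated dissolved gas over-reacts more than half of it away”.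

The simulation gave 11.2%, and midnight as best at 15.1%, a change of 3.9 percentage points against −3.7 points for summer. The neighbouring flask with 0.80 M of substrate shares the constants, csat and time, so its survival factor is again 0.437. It ended with 5.91% of over-reaction product beside its target, and applying the factor to the sum of that pair, 4.63% of the substrate charged should have survived as target. That neighbouring flask held 4.67% of target at 30.0 h.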